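**Strategy**

The 7-oxabicyclo[2.2.1]heptane is cut through its tetrahydrofuran ring O-7/C-1/C-2/C-3/C-4 (C-1 methyl-bearing bridgehead, C-3 gem-dimethyl carbon) as a formal (3+2) adduct: a ketone carbonyl supplies C-1 and O-7, a cyclopropane made of C-2, C-3 and C-4 supplies the rest. In one operation the cyclopropane bond C-2–C-4, absent from the target, breaks, the ketone oxygen bonds to C-4 with inversion and the released enol carbon C-2 bonds to C-1. The precursor is a cis-2,2-dimethylcyclopropanecarbaldehyde with a 3-oxobutyl chain on C-4, made from (S)-carvone, whose stereocentre thereby controls the whole bicycle. The arene side chain is attached afterwards by B-alkyl Suzuki coupling.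

Key step: step 6

Remark: locants C-1, C-2, C-3, C-4 and O-7 always mean the atoms that end up at these positions of the oxabicycle (C-2 side-chain carbon, C-4 bridgehead CH); 1, 13 and 14 are assumed to be purchased; 8 is a mixture at its two acetal carbons, the enol ether geometry of 10 is left open, and cyclopentadienyl rings on zirconium are drawn σ-bonded in the SMILES.

**Route**

Step 1
Reactants: 1 (S)-(+)-carvone
Product: 2 (5S)-5-(2-chloropropan-2-yl)-2-methylcyclohex-2-en-1-one
Conditions: HCl (gas), Et2O, 0 °C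
Reagents that add atoms: hydrogen chloride, Cl
Why: Markovnikov hydrochlorination of the electron-rich isopropenyl alkene through the tertiary cation leaves the conjugated enone and the stereocentre untouched.

Step 2
Reactants: 2 (5S)-5-(2-chloropropan-2-yl)-2-methylcyclohex-2-en-1-one
Product: 4 (1R,6S)-3,7,7-trimethylbicyclo[4.1.0]hept-3-en-2-one, via potassium dienolate 3 (not isolated)
Conditions: KOtBu, THF, −20 → 0 °C
Reagents that add atoms: none
Why: Kinetic α′-deprotonation and 3-exo-tet intramolecular alkylation of the tertiary chloride (the classical carvone hydrohalide to carenone closure) can only give the cis-fused cyclopropane, so the carvone stereocentre fixes both ring carbons, and the low temperature avoids base-induced ring expansion.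

Step 3
Reactants: 4 (1R,6S)-3,7,7-trimethylbicyclo[4.1.0]hept-3-en-2-one
Product: 6 (1R,6S)-3,7,7-trimethylbicyclo[4.1.0]hept-2-en-2-yl trifluoromethanesulfonate, via lithium enolate 5 (not isolated)
Conditions: LiBH(s-Bu)3, THF, −78 °C; then PhNTf2, −78 → 0 °C
Reagents that add atoms: N-phenylbis(trifluoromethanesulfonimide), O=S(=O)(N(c1ccccc1)S(=O)(=O)C(F)(F)F)C(F)(F)F
Why: Conjugate hydride addition to the β-unsubstituted enone gives one regiodefined enolate, which is O-sulfonylated to the vinyl triflate without touching the cyclopropane stereocentres.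

Step 4
Reactants: 6 (1R,6S)-3,7,7-trimethylbicyclo[4.1.0]hept-2-en-2-yl trifluoromethanesulfonate
Product: 7 (1R,6S)-3,7,7-trimethylbicyclo[4.1.0]hept-2-ene
Conditions: Pd(OAc)2 (5 mol %), PPh3, HCO2H, n-Bu3N, DMF, 60 °C
Reagents that add atoms: none
Why: Palladium-catalysed formate reduction of a vinyl triflate (oxidative addition, formate exchange, decarboxylation, C–H reductive elimination) leaves the double bond where the enolate was and gives the unnatural enantiomer of 2-carene.

Step 5
Reactants: 7 (1R,6S)-3,7,7-trimethylbicyclo[4.1.0]hept-2-ene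
Product: 9 (1R,3S)-2,2-dimethyl-3-(3-oxobutyl)cyclopropane-1-carbaldehyde, via ozonide 8 (not isolated)
Conditions: O3, CH2Cl2, −78 °C; then Me2S, −78 °C → rt
Reagents that add atoms: ozone, [O-][O+]=O
Why: Ozonolysis with reductive work-up cleaves the trisubstituted alkene to the aldehyde on one cyclopropane carbon and the methyl ketone at the end of the two-carbon tether on the other, keeping the cis-cyclopropane and both stereocentres.

Step 6
Reactants: 9 (1R,3S)-2,2-dimethyl-3-(3-oxobutyl)cyclopropane-1-carbaldehyde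
Product: 11 (1R,2S,4S)-1,3,3-trimethyl-7-oxabicyclo[2.2.1]heptane-2-carbaldehyde, via oxocarbenium silyl enol ether 10 (not isolated)
Conditions: Me3SiOTf (20 mol %), CH2Cl2, −78 → −30 °C; then Et3N
Reagents that add atoms: none
Why: Proposed new method: Me3SiOTf silylates the aldehyde oxygen, the ketone oxygen attacks C-4 from the side opposite the breaking C-2–C-4 bond, and the silyl enol ether released in 10 adds to the oxocarbenium carbon C-1 in a Mukaiyama-type aldol step that returns Me3Si+; the closest known reactions are the Lewis-acid-catalysed intramolecular (3+2) cross-cycloaddition of cyclopropane 1,1-diesters with tethered ketones to oxa-bridged [n.2.1] skeletons and the iminium-triggered opening of alkyl-substituted cyclopropanecarbaldehydes at a secondary ring carbon. The O-7–C-4 bond closes a tetrahydrofuran in the 5-exo mode of three-membered-ring opening, and the C-1–C-2 bond closes the cyclohexane ring in a 6-(enolexo)-exo-trig mode, which together give the 7-oxabicyclo[2.2.1]heptane. C-4 is set by inversion of the carvone-derived cyclopropane stereocentre, C-1 follows because the tethered enol ether can reach only one face of the oxocarbenium ion, and C-2 should carry the formyl group exo (on the side of O-7), which is the less hindered approach and the more stable epimer. The step needs the ring to open at the secondary C-4 and not at the dimethyl-substituted C-3: attack at C-4 is the 5-exo path at an unhindered secondary centre, whereas attack at C-3 is the 6-endo path at a fully substituted centre, the same competition that acid-catalysed cyclisation of 6,7-epoxylinalool settles mainly in favour of the tetrahydrofuran. The triflate counter-ion is not nucleophilic and no amine is present, so halide opening of the ring and aldol addition of the ketone to the aldehyde should not compete at low temperature, which also suppresses Cloke–Wilson isomerisation.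

Step 7
Reactants: 11 (1R,2S,4S)-1,3,3-trimethyl-7-oxabicyclo[2.2.1]heptane-2-carbaldehyde
Product: 12 (1R,2S,4S)-2-ethenyl-1,3,3-trimethyl-7-oxabicyclo[2.2.1]heptane
Conditions: Ph3PCH3Br, KN(SiMe3)2, THF, 0 °C; then 11, −78 → 0 °C
Reagents that add atoms: methyltriphenylphosphonium bromide, C[P+](c1ccccc1)(c1ccccc1)c1ccccc1.[Br-]
Why: Wittig methylenation of the aldehyde at low temperature should be faster than enolisation, so the exo configuration at C-2 and the oxygen bridge are preserved.

Step 8
Reactants: 13 methyl 3-(bromomethyl)-4-methoxybenzoate; 14 tributyl(prop-1-yn-1-yl)stannane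
Product: 15 methyl 3-(but-2-yn-1-yl)-4-methoxybenzoate
Conditions: Pd(PPh3)4 (5 mol %), THF, 65 °C
Reagents that add atoms: none
Why: Stille coupling of a benzylic bromide with an alkynylstannane forms the sp3–sp bond under neutral conditions that tolerate the ester and avoid alkyne-to-allene isomerisation.

Step 9
Reactants: 15 methyl 3-(but-2-yn-1-yl)-4-methoxybenzoate
Product: 17 methyl 3-[(2E)-3-iodobut-2-en-1-yl]-4-methoxybenzoate, via alkenylzirconocene chloride 16 (not isolated)
Conditions: Cp2Zr(H)Cl (1.5 equiv), THF, rt → 40 °C; then I2, 0 °C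
Reagents that add atoms: iodine, II
Why: Hydrozirconation adds Zr–H syn across the alkyne and, on equilibration with a small excess of reagent, places zirconium on the less hindered methyl-bearing carbon, and iodinolysis with retention gives the (E)-iodide while the ester is tolerated.

Step 10
Reactants: 12 (1R,2S,4S)-2-ethenyl-1,3,3-trimethyl-7-oxabicyclo[2.2.1]heptane; 17 methyl 3-[(2E)-3-iodobut-2-en-1-yl]-4-methoxybenzoate
Product: 19 methyl 4-methoxy-3-{(2E)-3-methyl-5-[(1R,2S,4S)-1,3,3-trimethyl-7-oxabicyclo[2.2.1]heptan-2-yl]pent-2-en-1-yl}benzoate, via B-alkyl-9-BBN 18 (not isolated)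
Conditions: 9-BBN, THF, rt; then 17, Pd(dppf)Cl2 (5 mol %), AsPh3, Cs2CO3, DMF/H2O, rt
Reagents that add atoms: none
Why: Anti-Markovnikov hydroboration of the terminal vinyl group followed by B-alkyl Suzuki–Miyaura coupling joins the fragments with retention of the (E)-alkene geometry and leaves ester, ethers and oxabicycle intact.

Step 11
Reactants: 19 methyl 4-methoxy-3-{(2E)-3-methyl-5-[(1R,2S,4S)-1,3,3-trimethyl-7-oxabicyclo[2.2.1]heptan-2-yl]pent-2-en-1-yl}benzoate
Product: 20 4-hydroxy-3-{(2E)-3-methyl-5-[(1R,2S,4S)-1,3,3-trimethyl-7-oxabicyclo[2.2.1]heptan-2-yl]pent-2-en-1-yl}benzoic acid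
Conditions: NaSEt (excess), DMF, 120 °C; then aq. HCl to pH 3
Reagents that add atoms: none
Why: Thiolate SN2 demethylation cleaves the methyl ester and the aryl methyl ether in one operation under non-acidic conditions that spare the tertiary bridged ether and the trisubstituted alkene.

**Compound list**

1 | (S)-(+)-carvone, (5S)-2-methyl-5-(prop-1-en-2-yl)cyclohex-2-en-1-one | CC1=CC[C@@H](CC1=O)C(C)=C | starting material
2 | (5S)-5-(2-chloropropan-2-yl)-2-methylcyclohex-2-en-1-one | CC1=CC[C@@H](CC1=O)C(C)(C)Cl | intermediate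
3 | potassium α′-dienolate of 2 | CC1=CC[C@@H](C=C1[O-])C(C)(C)Cl.[K+] | intermediate
4 | (1R,6S)-3,7,7-trimethylbicyclo[4.1.0]hept-3-en-2-one | CC1=CC[C@H]2[C@@H](C1=O)C2(C)C | intermediate
5 | lithium (1R,6S)-3,7,7-trimethylbicyclo[4.1.0]hept-2-en-2-olate | CC1=C([O-])[C@@H]2[C@H](CC1)C2(C)C.[Li+] | intermediate
6 | (1R,6S)-3,7,7-trimethylbicyclo[4.1.0]hept-2-en-2-yl trifluoromethanesulfonate | CC1=C(OS(=O)(=O)C(F)(F)F)[C@@H]2[C@H](CC1)C2(C)C | intermediate
7 | (1R,6S)-3,7,7-trimethylbicyclo[4.1.0]hept-2-ene (ent-2-carene) | CC1=C[C@@H]2[C@H](CC1)C2(C)C | intermediate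
8 | secondary ozonide of 7 (acetal carbons undefined) | CC12CC[C@H]3[C@@H](C(O1)OO2)C3(C)C | intermediate
9 | (1R,3S)-2,2-dimethyl-3-(3-oxobutyl)cyclopropane-1-carbaldehyde | O=C[C@@H]1[C@H](CCC(C)=O)C1(C)C | intermediate
10 | (2S)-5-methyl-2-[2-methyl-4-(trimethylsilyloxy)but-3-en-2-yl]-3,4-dihydro-2H-furan-1-ium trifluoromethanesulfonate | CC1=[O+][C@@H](CC1)C(C)(C)C=CO[Si](C)(C)C.[O-]S(=O)(=O)C(F)(F)F | intermediate
11 | (1R,2S,4S)-1,3,3-trimethyl-7-oxabicyclo[2.2.1]heptane-2-carbaldehyde | O=C[C@H]1C(C)(C)[C@@H]2CC[C@@]1(C)O2 | intermediate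
12 | (1R,2S,4S)-2-ethenyl-1,3,3-trimethyl-7-oxabicyclo[2.2.1]heptane | C=C[C@H]1C(C)(C)[C@@H]2CC[C@@]1(C)O2 | intermediate
13 | methyl 3-(bromomethyl)-4-methoxybenzoate | COC(=O)c1ccc(OC)c(CBr)c1 | starting material
14 | tributyl(prop-1-yn-1-yl)stannane | CC#C[Sn](CCCC)(CCCC)CCCC | starting material
15 | methyl 3-(but-2-yn-1-yl)-4-methoxybenzoate | COC(=O)c1ccc(OC)c(CC#CC)c1 | intermediate
16 | chlorobis(cyclopentadienyl)[(2E)-4-(2-methoxy-5-methoxycarbonylphenyl)but-2-en-2-yl]zirconium | COC(=O)c1ccc(OC)c(C/C=C(\C)[Zr](Cl)(C2C=CC=C2)C3C=CC=C3)c1 | intermediate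
17 | methyl 3-[(2E)-3-iodobut-2-en-1-yl]-4-methoxybenzoate | COC(=O)c1ccc(OC)c(C/C=C(\C)I)c1 | intermediate
18 | 9-{2-[(1R,2S,4S)-1,3,3-trimethyl-7-oxabicyclo[2.2.1]heptan-2-yl]ethyl}-9-borabicyclo[3.3.1]nonane | B1(CC[C@H]2C(C)(C)[C@@H]3CC[C@@]2(C)O3)C4CCCC1CCC4 | intermediate
19 | methyl 4-methoxy-3-{(2E)-3-methyl-5-[(1R,2S,4S)-1,3,3-trimethyl-7-oxabicyclo[2.2.1]heptan-2-yl]pent-2-en-1-yl}benzoate | C/C(=C\Cc1cc(C(=O)OC)ccc1OC)CC[C@H]1C(C)(C)[C@@H]2CC[C@@]1(C)O2 | intermediate
20 | 4-hydroxy-3-{(2E)-3-methyl-5-[(1R,2S,4S)-1,3,3-trimethyl-7-oxabicyclo[2.2.1]heptan-2-yl]pent-2-en-1-yl}benzoic acid | C/C(=C\Cc1cc(C(=O)O)ccc1O)CC[C@H]1C(C)(C)[C@@H]2CC[C@@]1(C)O2 | target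

**Step count**

Total step count: 11. Longest linear sequence: 9 steps (steps 1–7, 10 and 11); steps 8 and 9 make the arene fragment.

**Steps most likely to fail**

Step 6 (Proposed new method). The single formyl acceptor may not activate the ring enough. The ring may also open at the dimethyl-substituted C-3 instead of C-4, the formyl oxygen may close onto the ring (Cloke–Wilson isomerisation), or the ketone may add to the aldehyde in an aldol reaction.

Step 9. Zirconium may add partly to the benzyl-side alkyne carbon, so that a regioisomeric iodide is carried into the coupling, and excess hydride may attack the ester. The fallback sets out from 11 (together with 13), comes back at 19 and makes steps 7 to 10 unnecessary.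
- Wittig reaction of 11 with Ph3P=CHC(O)CH3 (toluene, 80 °C) gives (3E)-4-[(1R,2S,4S)-1,3,3-trimethyl-7-oxabicyclo[2.2.1]heptan-2-yl]but-3-en-2-one F1.
- H2 over Pd/C gives 4-[(1R,2S,4S)-1,3,3-trimethyl-7-oxabicyclo[2.2.1]heptan-2-yl]butan-2-one F2.
- LiN(i-Pr)2 and ClP(O)(OEt)2 give diethyl 4-[(1R,2S,4S)-1,3,3-trimethyl-7-oxabicyclo[2.2.1]heptan-2-yl]but-1-en-2-yl phosphate F3, which more LiN(i-Pr)2 converts in the same flask into (1R,2S,4S)-2-(but-3-yn-1-yl)-1,3,3-trimethyl-7-oxabicyclo[2.2.1]heptane F4.
- Zirconium-catalysed methylalumination (AlMe3, Cp2ZrCl2, CH2Cl2) gives dimethyl{(1E)-2-methyl-4-[(1R,2S,4S)-1,3,3-trimethyl-7-oxabicyclo[2.2.1]heptan-2-yl]but-1-en-1-yl}alane F5 with defined regio- and stereochemistry.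
- Pd(PPh3)4-catalysed coupling of F5 with benzylic bromide 13 gives 19.

Step 7. The basic ylide may enolise the β-alkoxy aldehyde before it adds, which would epimerise C-2 or open the oxygen bridge by β-elimination. The fallback is a two-stage Peterson olefination; it sets out from 11 and comes back at 12.
- Me3SiCH2MgCl with CeCl3 (weakly basic) adds to the aldehyde to give 1-[(1R,2R,4S)-1,3,3-trimethyl-7-oxabicyclo[2.2.1]heptan-2-yl]-2-(trimethylsilyl)ethan-1-ol F6 (both carbinol epimers).
- With the carbonyl gone, KH in THF effects the syn-elimination to 12.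

**Further compounds**

F1 | step 9 | (3E)-4-[(1R,2S,4S)-1,3,3-trimethyl-7-oxabicyclo[2.2.1]heptan-2-yl]but-3-en-2-one | CC(=O)/C=C/[C@H]1C(C)(C)[C@@H]2CC[C@@]1(C)O2
F2 | step 9 | 4-[(1R,2S,4S)-1,3,3-trimethyl-7-oxabicyclo[2.2.1]heptan-2-yl]butan-2-one | CC(=O)CC[C@H]1C(C)(C)[C@@H]2CC[C@@]1(C)O2
F3 | step 9 | diethyl 4-[(1R,2S,4S)-1,3,3-trimethyl-7-oxabicyclo[2.2.1]heptan-2-yl]but-1-en-2-yl phosphate | C=C(OP(=O)(OCC)OCC)CC[C@H]1C(C)(C)[C@@H]2CC[C@@]1(C)O2
F4 | step 9 | (1R,2S,4S)-2-(but-3-yn-1-yl)-1,3,3-trimethyl-7-oxabicyclo[2.2.1]heptane | C#CCC[C@H]1C(C)(C)[C@@H]2CC[C@@]1(C)O2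
F5 | step 9 | dimethyl{(1E)-2-methyl-4-[(1R,2S,4S)-1,3,3-trimethyl-7-oxabicyclo[2.2.1]heptan-2-yl]but-1-en-1-yl}alane | C[Al](C)/C=C(\C)CC[C@H]1C(C)(C)[C@@H]2CC[C@@]1(C)O2
F6 | step 7 | 1-[(1R,2R,4S)-1,3,3-trimethyl-7-oxabicyclo[2.2.1]heptan-2-yl]-2-(trimethylsilyl)ethan-1-ol | C[Si](C)(C)CC(O)[C@H]1C(C)(C)[C@@H]2CC[C@@]1(C)O2
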